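I took the easy step first, the rate at the moment the charges met, which is a rate constant times the two charged amounts.

    substrate ⇌ dormant form (K1 = 1.2, k1 = 4.2 s⁻¹, Ea1 = 69.0 kJ mol⁻¹, ΔH1 = −50.0 kJ mol⁻¹)
    substrate → target (k2 = 1.2 × 10⁻⁴ s⁻¹, Ea2 = 84.0 kJ mol⁻¹)
    substrate + target → 2 target (k3 = 3100 M⁻¹ s⁻¹, Ea3 = 34.0 kJ mol⁻¹)
    target ⇌ isomer of the product (K4 = 9.9, k4 = 0.50 s⁻¹, Ea4 = 67.0 kJ mol⁻¹, ΔH4 = −43.0 kJ mol⁻¹)
    (constants at 0 °C)

| flask | substrate | target | temperature | time |
|---|---|---|---|---|
| midnight | 5.0 mM | 0.250 mM | 10 °C | 4.0 s |
| winter | 5.0 mM | 0.250 mM | 0 °C | 4.0 s |

- which of the two there is more of at the end, midnight (target / isomer of the product)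
- which of the two there is more of at the end, winter (target / isomer of the product)
- amount of target at the end, in percent of the substrate charged, midnight
- amount of target at the end, in percent of the substrate charged, winter

- the constants hold at 0 °C; other temperatures follow from the activation energies and enthalpies

At midnight, 10 °C, the constants had moved: the autocatalytic rate constant to 5260 M⁻¹ s⁻¹, the dormant equilibrium constant to 0.551, the forward constant of target to isomer of the product to 1.42 s⁻¹, and its equilibrium constant to 5.07. With no dormant form charged, the midnight flask started, by my reckoning, at 6.57 mM s⁻¹.

The first slowing came from the dormant form, which left a fraction 0.645 of the pool of substrate and dormant form free, so the rate reckoned at the charged amounts came down to 4.24 mM s⁻¹. Per target, that gave a logistic growth constant of 17.8 s⁻¹. That constant meant a doubling time of 0.0389 s for target at midnight, longer than the 0.0201 s relaxation half-life of substrate and dormant form at midnight, so I kept the factor in the reckoning.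

The second slowing was the leak of target to isomer of the product, which trimmed the growth constant by a factor 0.920. The accumulated slowing shows in the lag, the time for the logistic burst to reach its midpoint. The first round gave 0.168 s. Going round again with the leak charged gave the lag, the natural logarithm of substrate over target divided by the net growth constant, 0.183 s.

That lag was shorter than the 4.0 s run. So I treated the combined charge, 105 % of the substrate charged, as target at the lag, then relaxing at the summed rate 1.70 s⁻¹. The share of the distance to equilibrium still open at the end was 0.00154. I committed to 17.4 % of target at midnight, with isomer of the product ahead.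

In winter the same steps gave a lag of 0.434 s, a relaxation rate of 0.551 s⁻¹ and an open share of 0.140. I committed to 23.0 % of target, with isomer of the product ahead.

The forecast named isomer of the product for midnight and isomer of the product for winter, with 17.4 % and 22.6 % of target, its winter figure lying below mine, and held that “the outcome is set by how far the target then relaxes toward its isomer”.

The midnight flask gave isomer of the product ahead, with 17.4 % of target against 87.6 % of isomer of the product. The winter flask gave isomer of the product ahead, with 23.5 % against 81.4 %. I then took the midnight flask read at 1.0 s. Counting from the lag of 0.183 s, I gave it 0.817 s of relaxation, which left an open share of 0.250, and I reckoned 39.2 % of target. That flask held 39.9 % of target.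

The constants used here are made up; the result is computed.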